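**Retrosynthetic overview** (isochromanone numbering: C1 lactone carbonyl, O2, C3 hemiketal carbon, C4 CH–CH3, C4a–C8a ring A)
1. The lactol ring is the ring tautomer of a keto acid: C1 (on C8a) and C3 are both carbonyl-level carbons joined only through O2, so C3 equilibrates and C4 is the only independent stereocentre.
2. This feature lets a temporary C1–C3 bond stand in for O2: the target is an O-inserted 2-hydroxyindan-1-one, and periodate cleavage of that α-ketol followed by hemiketalisation gives the lactol.
3. C4a–C4 is formed by closing this temporary five-membered ring (C8a–C1–C3–C4–C4a): enantioselective palladium-catalysed reductive Heck cyclisation of an aryl bromide (Br on C4a) onto a crotonyl ketone on C8a.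
4. In the indanone C4 is β to the ketone and cannot epimerise; C3 is then built up by α-methylenation, epoxidation and opening of the spiro-epoxide with 2,4-bis(benzyloxy)-5,6-dimethylbenzoic acid.
5. Ring order: ring A (bought) → temporary cyclopentanone (step 4) → oxirane (step 8) → lactol ring (step 13); hydrogenolysis then frees the three phenols.

Key step: step 4

Remark: the (R)-bisphosphine is assumed to give the (3R)-indanone; if the sense of induction is the opposite, its enantiomer is used and nothing else changes.
Remark: the (3R) hemiketal (3-OH trans to 4-CH3, axial and anomerically stabilised) is taken as the thermodynamic configuration, reached by ring–chain tautomerism.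
Remark: 4,5-dimethylbenzene-1,3-diol is taken as a commercial starting material.

**Step 1**
Reactants: 1 1-bromo-3,5-dimethoxybenzene
Product: 2 2-bromo-4,6-dimethoxybenzaldehyde
Conditions: POCl3, DMF, 0 to 90 °C; then H2O
Reagents that add atoms: N,N-dimethylformamide, CN(C)C=O; water, O
Why: Vilsmeier–Haack formylation, in which the chloroiminium ion should attack the position para to one methoxy group and ortho to the other (next to bromine) rather than the more crowded position between the two methoxy groups.

**Step 2**
Reactants: 2 2-bromo-4,6-dimethoxybenzaldehyde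
Product: 3 1-bromo-3,5-dimethoxy-2-methylbenzene
Conditions: Et3SiH (3 equiv), CF3CO2H, CH2Cl2, 0 °C to rt
Reagents that add atoms: none
Why: Ionic hydrogenation, in which the methoxy-stabilised benzylic cation is reduced twice by the silane, turning the formyl group into the future C5 methyl group while the aryl bromide stays inert.

**Step 3**
Reactants: 3 1-bromo-3,5-dimethoxy-2-methylbenzene; 4 (E)-but-2-enoyl chloride
Product: 5 (E)-1-(2-bromo-4,6-dimethoxy-3-methylphenyl)but-2-en-1-one
Conditions: AlCl3 (1.2 equiv), CH2Cl2, −20 to 0 °C; cold aqueous work-up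
Reagents that add atoms: none
Why: Friedel–Crafts acylation, in which the acylium ion should enter the position para to a methoxy group (future C8a, between bromine and the C8 methoxy group) as in step 1, and low temperature should keep both methyl ethers and the (E)-enone intact.

**Step 4**
Reactants: 5 (E)-1-(2-bromo-4,6-dimethoxy-3-methylphenyl)but-2-en-1-one
Product: 6 (3R)-5,7-dimethoxy-3,4-dimethyl-2,3-dihydro-1H-inden-1-one
Conditions: Pd(OAc)2 (5 mol%), (R)-3,5-Xyl-MeO-BIPHEP (7.5 mol%), HCO2Na (1.5 equiv), DMF, 80 °C
Reagents that add atoms: none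
Why: Oxidative addition of the C4a–Br bond to zerovalent palladium carrying the chiral bisphosphine gives an arylpalladium bromide whose only reachable alkene is the (E)-enone on C8a; intramolecular insertion (conjugate arylation, formally 5-endo-trig) forms the C4a–C4 bond and a palladium enolate, and formate delivers the hydrogen to C2 and returns divalent palladium to the zerovalent state with loss of CO2. The closest known reaction type is the palladium-catalysed enantioselective reductive Heck cyclisation of 2'-halo- or 2'-sulfonyloxy-aryl enones to 3-substituted indan-1-ones. The five-membered carbocycle C8a–C1–C3–C4–C4a is closed by attack of the aryl carbon on the enone β-carbon, the C1–C3 bond being the temporary tether that is cut in step 13. The new stereocentre (C3 of the indanone, C4 of the target) is set by the ligand, which differentiates the two faces of the enone in the insertion step, and because it lies β to the ketone it cannot epimerise in later steps. The step needs cyclisation to outrun hydrodebromination and conjugate reduction of the enone, which the short tether and the (E)-geometry favour, and it needs the C8 oxygen to stay methylated so that no 2'-hydroxy enone can close to a chromanone.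

**Step 5**
Reactants: 6 (3R)-5,7-dimethoxy-3,4-dimethyl-2,3-dihydro-1H-inden-1-one
Product: 7 (3R)-7-hydroxy-5-methoxy-3,4-dimethyl-2,3-dihydro-1H-inden-1-one
Conditions: BCl3 (1.5 equiv), CH2Cl2, −78 to 0 °C; then H2O
Reagents that add atoms: none
Why: Chelation-controlled aryl methyl ether cleavage, in which BCl3 bridges the ketone oxygen and the peri methoxy oxygen and should remove only that methyl group, leaving the other methoxy group and the stereocentre untouched.

**Step 6**
Reactants: 7 (3R)-7-hydroxy-5-methoxy-3,4-dimethyl-2,3-dihydro-1H-inden-1-one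
Product: 8 (3R)-7-(benzyloxy)-5-methoxy-3,4-dimethyl-2,3-dihydro-1H-inden-1-one
Conditions: BnBr, K2CO3, DMF, 60 °C
Reagents that add atoms: benzyl bromide, BrCc1ccccc1
Why: Williamson etherification of the phenoxide; the benzyl group should shield the phenol from formaldehyde, peroxide and periodate and leaves with the other two benzyl groups in the last step.

**Step 7**
Reactants: 8 (3R)-7-(benzyloxy)-5-methoxy-3,4-dimethyl-2,3-dihydro-1H-inden-1-one
Product: 9 (3S)-7-(benzyloxy)-5-methoxy-3,4-dimethyl-2-methylidene-2,3-dihydro-1H-inden-1-one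
Conditions: (CH2O)n, N-methylanilinium trifluoroacetate, THF, reflux; used at once
Reagents that add atoms: formaldehyde (as paraformaldehyde), C=O
Why: Mannich-type α-methylenation at the only enolisable position (C2), followed by loss of the amine to give the exocyclic enone; C3 is not acidic and keeps its configuration, and the enone is carried on immediately because 2-methyleneindanones dimerise on standing.

**Step 8**
Reactants: 9 (3S)-7-(benzyloxy)-5-methoxy-3,4-dimethyl-2-methylidene-2,3-dihydro-1H-inden-1-one
Product: 10 (2S,3S)-7-(benzyloxy)-5-methoxy-3,4-dimethylspiro[indene-2,2'-oxiran]-1(3H)-one (epoxide oxygen trans to the 3-methyl group)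
Conditions: 30% H2O2, NaOH (cat.), MeOH–THF, 0 °C
Reagents that add atoms: hydrogen peroxide, OO
Why: Weitz–Scheffer nucleophilic epoxidation, in which hydroperoxide adds to the exocyclic methylene carbon and the enolate closes the oxirane, expected mainly with oxygen anti to the 3-methyl group; the configuration of this spiro carbon is erased in step 13, so either epimer would serve.

**Step 9**
Reactants: 11 4,5-dimethylbenzene-1,3-diol
Product: 12 2,4-dihydroxy-5,6-dimethylbenzaldehyde
Conditions: POCl3, DMF, MeCN, 0 °C to rt; then H2O, 50 °C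
Reagents that add atoms: N,N-dimethylformamide, CN(C)C=O; water, O
Why: Vilsmeier–Haack formylation of a resorcinol, which should occur para to one hydroxyl and ortho to the other (next to the methyl group), as with orcinol, and not between the two hydroxyl groups.

**Step 10**
Reactants: 12 2,4-dihydroxy-5,6-dimethylbenzaldehyde
Product: 13 2,4-bis(benzyloxy)-5,6-dimethylbenzaldehyde
Conditions: BnBr (2.5 equiv), K2CO3, DMF, 70 °C
Reagents that add atoms: benzyl bromide, BrCc1ccccc1
Why: Double Williamson etherification; the chelated ortho hydroxyl reacts more slowly, hence excess benzyl bromide and warming.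

**Step 11**
Reactants: 13 2,4-bis(benzyloxy)-5,6-dimethylbenzaldehyde
Product: 14 2,4-bis(benzyloxy)-5,6-dimethylbenzoic acid
Conditions: NaClO2, NaH2PO4, 2-methyl-2-butene, t-BuOH–THF–H2O, rt
Reagents that add atoms: sodium chlorite, [Na+].[O-]Cl=O
Why: Pinnick oxidation should convert the hindered aldehyde into the acid without touching the benzyl ethers, the alkene trapping hypochlorous acid that would otherwise chlorinate the electron-rich ring.

**Step 12**
Reactants: 10 (2S,3S)-7-(benzyloxy)-5-methoxy-3,4-dimethylspiro[indene-2,2'-oxiran]-1(3H)-one; 14 2,4-bis(benzyloxy)-5,6-dimethylbenzoic acid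
Product: 15 [(2S,3S)-7-(benzyloxy)-2-hydroxy-5-methoxy-3,4-dimethyl-1-oxo-2,3-dihydro-1H-inden-2-yl]methyl 2,4-bis(benzyloxy)-5,6-dimethylbenzoate
Conditions: Cs2CO3 (0.3 equiv), DMF, 60 °C
Reagents that add atoms: none
Why: SN2 opening of the spiro-epoxide by the caesium carboxylate at the unhindered methylene carbon (the quaternary α-keto carbon cannot be attacked), which frees the tertiary hydroxyl and installs the whole ester side chain with retention at C2 because its C–O bond is not broken.

**Step 13**
Reactants: 15 [(2S,3S)-7-(benzyloxy)-2-hydroxy-5-methoxy-3,4-dimethyl-1-oxo-2,3-dihydro-1H-inden-2-yl]methyl 2,4-bis(benzyloxy)-5,6-dimethylbenzoate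
Product: 17 [(3R,4S)-8-(benzyloxy)-3-hydroxy-6-methoxy-4,5-dimethyl-1-oxo-3,4-dihydro-1H-isochromen-3-yl]methyl 2,4-bis(benzyloxy)-5,6-dimethylbenzoate, via open-chain keto acid 16 (not isolated)
Conditions: H5IO6 (1.5 equiv), THF–H2O, 0 °C to rt
Reagents that add atoms: water, O
Why: Malaprade-type α-ketol cleavage, in which a cyclic periodate ester of the tertiary hydroxyl and the hydrated ketone cuts the temporary C1–C3 bond to an aryl carboxylic acid and a ketone that should close spontaneously to the six-membered lactol; C3 equilibrates through the open form to the hemiketal with hydroxyl trans to the C4 methyl group, while C4 is not touched.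

**Step 14**
Reactants: 17 [(3R,4S)-8-(benzyloxy)-3-hydroxy-6-methoxy-4,5-dimethyl-1-oxo-3,4-dihydro-1H-isochromen-3-yl]methyl 2,4-bis(benzyloxy)-5,6-dimethylbenzoate
Product: 18 [(3R,4S)-3,8-dihydroxy-6-methoxy-4,5-dimethyl-1-oxo-3,4-dihydro-1H-isochromen-3-yl]methyl 2,4-dihydroxy-5,6-dimethylbenzoate
Conditions: H2 (1 atm), 10% Pd/C, EtOAc, rt
Reagents that add atoms: none
Why: Hydrogenolysis of the three aryl benzyl ethers under neutral conditions, which avoids acid or base that could enolise the open keto acid form and epimerise C4; the esters, the lactol and the methyl ether should be inert.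

**Compound list**
1 | 1-bromo-3,5-dimethoxybenzene | COc1cc(Br)cc(OC)c1 | starting material
2 | 2-bromo-4,6-dimethoxybenzaldehyde | COc1cc(Br)c(C=O)c(OC)c1 | intermediate
3 | 1-bromo-3,5-dimethoxy-2-methylbenzene | COc1cc(Br)c(C)c(OC)c1 | intermediate
4 | (E)-but-2-enoyl chloride | C/C=C/C(=O)Cl | starting material
5 | (E)-1-(2-bromo-4,6-dimethoxy-3-methylphenyl)but-2-en-1-one | C/C=C/C(=O)c1c(Br)c(C)c(OC)cc1OC | intermediate
6 | (3R)-5,7-dimethoxy-3,4-dimethyl-2,3-dihydro-1H-inden-1-one | COc1cc(OC)c2c(c1C)[C@H](C)CC2=O | intermediate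
7 | (3R)-7-hydroxy-5-methoxy-3,4-dimethyl-2,3-dihydro-1H-inden-1-one | COc1cc(O)c2c(c1C)[C@H](C)CC2=O | intermediate
8 | (3R)-7-(benzyloxy)-5-methoxy-3,4-dimethyl-2,3-dihydro-1H-inden-1-one | COc1cc(OCc3ccccc3)c2c(c1C)[C@H](C)CC2=O | intermediate
9 | (3S)-7-(benzyloxy)-5-methoxy-3,4-dimethyl-2-methylidene-2,3-dihydro-1H-inden-1-one | COc1cc(OCc3ccccc3)c2c(c1C)[C@H](C)C(=C)C2=O | intermediate
10 | (2S,3S)-7-(benzyloxy)-5-methoxy-3,4-dimethylspiro[indene-2,2'-oxiran]-1(3H)-one, epoxide oxygen trans to 3-CH3 | COc1cc(OCc3ccccc3)c2c(c1C)[C@H](C)[C@]4(CO4)C2=O | intermediate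
11 | 4,5-dimethylbenzene-1,3-diol | Cc1cc(O)cc(O)c1C | starting material
12 | 2,4-dihydroxy-5,6-dimethylbenzaldehyde | Cc1c(C)c(C=O)c(O)cc1O | intermediate
13 | 2,4-bis(benzyloxy)-5,6-dimethylbenzaldehyde | Cc1c(C)c(C=O)c(OCc2ccccc2)cc1OCc1ccccc1 | intermediate
14 | 2,4-bis(benzyloxy)-5,6-dimethylbenzoic acid | Cc1c(C)c(C(=O)O)c(OCc2ccccc2)cc1OCc1ccccc1 | intermediate
15 | [(2S,3S)-7-(benzyloxy)-2-hydroxy-5-methoxy-3,4-dimethyl-1-oxo-2,3-dihydro-1H-inden-2-yl]methyl 2,4-bis(benzyloxy)-5,6-dimethylbenzoate (2-OH trans to 3-CH3) | COc1cc(OCc3ccccc3)c2c(c1C)[C@H](C)[C@](O)(COC(=O)c1c(OCc3ccccc3)cc(OCc3ccccc3)c(C)c1C)C2=O | intermediate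
16 | 2-(benzyloxy)-6-[(2S)-4-{[2,4-bis(benzyloxy)-5,6-dimethylbenzoyl]oxy}-3-oxobutan-2-yl]-4-methoxy-5-methylbenzoic acid | COc1cc(OCc3ccccc3)c(C(=O)O)c(c1C)[C@H](C)C(=O)COC(=O)c1c(OCc3ccccc3)cc(OCc3ccccc3)c(C)c1C | intermediate
17 | [(3R,4S)-8-(benzyloxy)-3-hydroxy-6-methoxy-4,5-dimethyl-1-oxo-3,4-dihydro-1H-isochromen-3-yl]methyl 2,4-bis(benzyloxy)-5,6-dimethylbenzoate | COc1cc(OCc3ccccc3)c2c(c1C)[C@H](C)[C@](O)(COC(=O)c1c(OCc3ccccc3)cc(OCc3ccccc3)c(C)c1C)OC2=O | intermediate
18 | [(3R,4S)-3,8-dihydroxy-6-methoxy-4,5-dimethyl-1-oxo-3,4-dihydro-1H-isochromen-3-yl]methyl 2,4-dihydroxy-5,6-dimethylbenzoate | COc1cc(O)c2c(c1C)[C@H](C)[C@](O)(COC(=O)c1c(O)cc(O)c(C)c1C)OC2=O | target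

**Step count and risks**
Total steps: 14. Longest linear sequence: 11 (steps 1–8 and 12–14).

Steps most likely to fail:

1. Step 4. The arylpalladium bromide may be reduced by formate before it inserts (hydrodebromination), the enone may undergo conjugate reduction, or the ligand may discriminate the enone faces poorly on this hindered, twisted aryl ketone. Fallback, from 5 back to 6, with the polarity of the closure inverted: Miyaura borylation of 5 (B2pin2, PdCl2(dppf), KOAc, dioxane, 80 °C) should give (E)-1-[4,6-dimethoxy-3-methyl-2-(4,4,5,5-tetramethyl-1,3,2-dioxaborolan-2-yl)phenyl]but-2-en-1-one F1. Its aryl–boron bond would be transmetallated to monovalent rhodium carrying (R)-BINAP ([RhCl(C2H4)2]2, aqueous KOH, dioxane, 40 °C); intramolecular asymmetric 1,4-addition and protonation of the rhodium enolate by water would return indanone 6.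

2. Step 3. Acylation may go to the position between the two methoxy groups, or AlCl3 may cleave the methyl ether ortho to the new ketone so that the freed phenol adds to the enone. Fallback, from 3 back to 5, building the ketone by carbonyl addition instead of acylium chemistry: a second Vilsmeier–Haack formylation (POCl3, DMF) should give 2-bromo-4,6-dimethoxy-3-methylbenzaldehyde F2. Addition of allylmagnesium bromide (THF, −78 °C) would give racemic 1-(2-bromo-4,6-dimethoxy-3-methylphenyl)but-3-en-1-ol F3. Oxidation with DMP would give 1-(2-bromo-4,6-dimethoxy-3-methylphenyl)but-3-en-1-one F4, and DBU would move the double bond into conjugation to return (E)-enone 5.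

3. Step 13. Formation of the cyclic periodate ester may be too slow because the electron-rich, hindered aryl ketone hydrates poorly, giving incomplete cleavage or oxidation of the arene on long exposure. Fallback, from 15 back to 16 (which closes to 17), cleaving a glycol instead of a ketol: NaBH4 (MeOH–THF, 0 °C) should reduce the ketone to [(2S,3S)-7-(benzyloxy)-1,2-dihydroxy-5-methoxy-3,4-dimethyl-2,3-dihydro-1H-inden-2-yl]methyl 2,4-bis(benzyloxy)-5,6-dimethylbenzoate F5 (either C1 epimer serves). NaIO4 (THF–H2O) would cleave the 1,2-diol to (3S)-3-[3-(benzyloxy)-2-formyl-5-methoxy-6-methylphenyl]-2-oxobutyl 2,4-bis(benzyloxy)-5,6-dimethylbenzoate F6, and Pinnick oxidation of the aldehyde (NaClO2, NaH2PO4, 2-methyl-2-butene) would give keto acid 16.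

**Further compounds**
F1 | step 4 | (E)-1-[4,6-dimethoxy-3-methyl-2-(4,4,5,5-tetramethyl-1,3,2-dioxaborolan-2-yl)phenyl]but-2-en-1-one | C/C=C/C(=O)c1c(B2OC(C)(C)C(C)(C)O2)c(C)c(OC)cc1OC
F2 | step 3 | 2-bromo-4,6-dimethoxy-3-methylbenzaldehyde | COc1cc(OC)c(C=O)c(Br)c1C
F3 | step 3 | 1-(2-bromo-4,6-dimethoxy-3-methylphenyl)but-3-en-1-ol (racemic) | C=CCC(O)c1c(Br)c(C)c(OC)cc1OC
F4 | step 3 | 1-(2-bromo-4,6-dimethoxy-3-methylphenyl)but-3-en-1-one | C=CCC(=O)c1c(Br)c(C)c(OC)cc1OC
F5 | step 13 | [(2S,3S)-7-(benzyloxy)-1,2-dihydroxy-5-methoxy-3,4-dimethyl-2,3-dihydro-1H-inden-2-yl]methyl 2,4-bis(benzyloxy)-5,6-dimethylbenzoate (C1 epimers) | COc1cc(OCc3ccccc3)c2c(c1C)[C@H](C)[C@](O)(COC(=O)c1c(OCc3ccccc3)cc(OCc3ccccc3)c(C)c1C)C2O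
F6 | step 13 | (3S)-3-[3-(benzyloxy)-2-formyl-5-methoxy-6-methylphenyl]-2-oxobutyl 2,4-bis(benzyloxy)-5,6-dimethylbenzoate | COc1cc(OCc3ccccc3)c(C=O)c(c1C)[C@H](C)C(=O)COC(=O)c1c(OCc3ccccc3)cc(OCc3ccccc3)c(C)c1C
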